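**Retrosynthetic overview**
1. C40 = ring A C15 phosphonium salt + 2,7-dimethylocta-2,4,6-trienedial (C10) + ring B C15 keto-phosphonium salt; two Wittig olefinations (C11=C12 first, C11'=C12' last).
2. Ring B side chain: the 6'-hydroxy-8'-ketone comes from a C7'≡C8' alkyne by trans-hydrosilylation and Tamao–Fleming oxidation; the alkyne is put on by acetylide addition to the quinone monoketal obtained by oxidative dearomatisation of 2,6-dimethylphenol.
3. Key step: enantioselective copper hydride desymmetrisation of the achiral 4-alkynyl-4-silyloxy-3,5-dimethylcyclohexa-2,5-dienone sets C5' and C6' together; a conjugate methylation then completes the gem-dimethyl group.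
4. Ring A: asymmetric transfer hydrogenation of ketoisophorone sets C3; reductive enol triflation and Sonogashira coupling with the same enynol give the acetylenic C15 unit.
5. No ring is made by cyclisation: ring B is the dearomatised xylenol ring (elaborated first), ring A is the ketoisophorone ring.

Assumption: 1, 4 (pure E isomer), 18 and 25 are bought; the sense of induction in steps 3 and 8 is assigned by analogy with isophorone and with aryl ketones, and the antipodal ligand is taken if the first run shows the opposite sense.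

**Step 1**
Reactants: 1 2,6-dimethylphenol
Product: 3 4,4-dimethoxy-2,6-dimethylcyclohexa-2,5-dien-1-one, via 4-methoxy-2,6-dimethylphenol 2 (not isolated)
Conditions: PhI(OAc)2 (2.2 equiv), MeOH, 0 °C to rt
Reagents that add atoms: methanol, CO
Why: Hypervalent-iodine oxidative dearomatisation: two successive two-electron phenol oxidations in methanol (para-methoxylation, then ketalisation) give the quinone monoketal, the ortho positions being blocked by the methyl groups.

**Step 2**
Reactants: 3 4,4-dimethoxy-2,6-dimethylcyclohexa-2,5-dien-1-one; 4 (E)-3-methylpent-2-en-4-yn-1-ol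
Product: 8 3,5-dimethyl-4-[(E)-3-methyl-5-(triethylsilyloxy)pent-3-en-1-ynyl]-4-(triethylsilyloxy)cyclohexa-2,5-dien-1-one, via dilithio enynol 5 (not isolated), via dilithium ketal adduct 6 (not isolated), via bis-silyl ketal 7 (not isolated)
Conditions: 4, n-BuLi (2.05 equiv), THF, −78 to 0 °C; 3, −78 °C; Et3SiOTf (2.3 equiv), −78 to 0 °C; then 5% aq. oxalic acid/THF, 0 °C, 20 min
Reagents that add atoms: triethylsilyl trifluoromethanesulfonate, CC[Si](CC)(CC)OS(=O)(=O)C(F)(F)F; water, O
Why: 1,2-Addition of the lithium acetylide to the only free carbonyl of the quinone monoketal, O-silylation of both lithium alkoxides and mild ketal hydrolysis give the achiral, mirror-symmetric cross-conjugated dienone (a protected p-quinol).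

**Step 3 (key step)**
Reactants: 8 3,5-dimethyl-4-[(E)-3-methyl-5-(triethylsilyloxy)pent-3-en-1-ynyl]-4-(triethylsilyloxy)cyclohexa-2,5-dien-1-one
Product: 10 (4R,5R)-3,5-dimethyl-4-[(E)-3-methyl-5-(triethylsilyloxy)pent-3-en-1-ynyl]-4-(triethylsilyloxy)cyclohex-2-en-1-one, via silyl dienol ether 9 (not isolated)
Conditions: Cu(OAc)2·H2O (3 mol%), (S)-DTBM-SEGPHOS (3.3 mol%), (EtO)2MeSiH (1.3 equiv), toluene, −30 to 0 °C; then K2CO3 (0.1 equiv), MeOH, 0 °C; minor diastereomer removed by chromatography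
Reagents that add atoms: none
Why: Proposed new method: a bisphosphine-ligated copper hydride adds hydride to the β-carbon of one of the two enantiotopic enone arms; the bulky OSiEt3 group blocks its own face, so hydride enters syn to the slim alkynyl group and the 5-methyl ends up cis to the oxygen, and the chiral ligand accepts only the arm whose preferred enone face is this open face, which fixes C4 and C5 together as (4R,5R); the product leaves the cycle as a silyl dienol ether that is no longer a Michael acceptor, so the second arm is not reduced; the closest known reaction types are the asymmetric copper hydride 1,4-reduction of β,β-disubstituted cyclohexenones such as isophorone and copper-catalysed desymmetrising conjugate additions to 4,4-disubstituted cyclohexadienones.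

**Step 4**
Reactants: 10 (4R,5R)-3,5-dimethyl-4-[(E)-3-methyl-5-(triethylsilyloxy)pent-3-en-1-ynyl]-4-(triethylsilyloxy)cyclohex-2-en-1-one
Product: 12 (4R,5R)-3,3,5-trimethyl-4-[(E)-3-methyl-5-(triethylsilyloxy)pent-3-en-1-ynyl]-4-(triethylsilyloxy)cyclohexan-1-one, via trimethylsilyl enol ether 11 (not isolated)
Conditions: Me2CuLi (2.5 equiv, from MeLi and CuI), Me3SiCl (4 equiv), THF/Et2O, −78 to −30 °C; aq. NH4Cl; then K2CO3 (0.1 equiv), MeOH, 0 °C
Reagents that add atoms: methyllithium (delivered as Me2CuLi), C[Li]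
Why: Silyl-chloride-accelerated Gilman conjugate addition to the remaining β-methyl enone builds the gem-dimethyl carbon, which is not a stereocenter, and leaves C4 and C5 untouched.

**Step 5**
Reactants: 12 (4R,5R)-3,3,5-trimethyl-4-[(E)-3-methyl-5-(triethylsilyloxy)pent-3-en-1-ynyl]-4-(triethylsilyloxy)cyclohexan-1-one
Product: 13 (4S,5R)-4-[(1Z,3E)-2-(benzyldimethylsilyl)-3-methyl-5-(triethylsilyloxy)penta-1,3-dienyl]-3,3,5-trimethyl-4-(triethylsilyloxy)cyclohexan-1-one
Conditions: BnMe2SiH (1.5 equiv), [Cp*Ru(MeCN)3]PF6 (5 mol%), acetone, 0 °C to rt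
Reagents that add atoms: benzyldimethylsilane, C[SiH](C)Cc1ccccc1
Why: Trost ruthenium-catalysed trans-hydrosilylation puts silicon on the alkyne carbon remote from the oxygen-bearing quaternary carbon (electronic bias of the propargylic oxygen plus steric bulk), which is the carbon that becomes C8'=O; the descriptor at C4 changes only because the priorities change.

**Step 6**
Reactants: 13 (4S,5R)-4-[(1Z,3E)-2-(benzyldimethylsilyl)-3-methyl-5-(triethylsilyloxy)penta-1,3-dienyl]-3,3,5-trimethyl-4-(triethylsilyloxy)cyclohexan-1-one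
Product: 15 (4R,5R)-4-hydroxy-4-[(E)-5-hydroxy-3-methyl-2-oxopent-3-enyl]-3,3,5-trimethylcyclohexan-1-one, via fluorosilane diol 14 (not isolated)
Conditions: Bu4NF (4 equiv), THF, 0 °C to rt; then KHCO3, 30% H2O2, MeOH, 0 °C to rt
Reagents that add atoms: hydrogen peroxide, OO
Why: Fluoride removes the benzyl group from silicon and both triethylsilyl ethers, and Tamao–Fleming oxidation of the C–Si bond gives the enol and hence the β-hydroxy ketone (aldol-surrogate sequence) under bicarbonate conditions too mild for retro-aldol cleavage or epoxidation of the α-methyl enone.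

**Step 7**
Reactants: 15 (4R,5R)-4-hydroxy-4-[(E)-5-hydroxy-3-methyl-2-oxopent-3-enyl]-3,3,5-trimethylcyclohexan-1-one
Product: 17 [(E)-5-[(1R,6R)-1-hydroxy-2,2,6-trimethyl-4-oxocyclohexyl]-3-methyl-4-oxopent-2-enyl]triphenylphosphonium bromide, via allylic bromide 16 (not isolated)
Conditions: CBr4 (1.05 equiv), PPh3 (1.1 equiv), CH2Cl2, 0 °C; then PPh3 (1.1 equiv), rt
Reagents that add atoms: carbon tetrabromide, BrC(Br)(Br)Br; triphenylphosphine, c1ccc(cc1)P(c1ccccc1)c1ccccc1
Why: Appel bromination of the primary allylic alcohol (the hindered tertiary alcohol does not react) followed by SN2 quaternisation of the activated γ-bromo enone with PPh3 gives the Wittig salt under neutral conditions with retention of the E geometry.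

**Step 8**
Reactants: 18 2,6,6-trimethylcyclohex-2-ene-1,4-dione
Product: 19 (4R)-4-hydroxy-2,6,6-trimethylcyclohex-2-en-1-one
Conditions: RuCl(p-cymene)[(R,R)-TsDPEN] (0.5 mol%), i-PrOH, rt
Reagents that add atoms: none
Why: Noyori asymmetric transfer hydrogenation reduces only the unhindered C4 carbonyl (C1 is flanked by CMe2 and the C-methyl carbon), the (R,R)-diamine ligand giving the (4R)-alcohol with the ring alkene in the place of the aryl group of the usual model; this carbon becomes C3 of the target.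

**Step 9**
Reactants: 19 (4R)-4-hydroxy-2,6,6-trimethylcyclohex-2-en-1-one
Product: 20 (4R)-2,6,6-trimethyl-4-(triethylsilyloxy)cyclohex-2-en-1-one
Conditions: Et3SiCl, imidazole, CH2Cl2, 0 °C
Reagents that add atoms: chlorotriethylsilane, CC[Si](Cl)(CC)CC
Why: Standard silylation masks the alcohol for the hydride and triflation chemistry of the next step and comes off without a separate step in step 12.

**Step 10**
Reactants: 20 (4R)-2,6,6-trimethyl-4-(triethylsilyloxy)cyclohex-2-en-1-one
Product: 22 (4S)-2,6,6-trimethyl-4-(triethylsilyloxy)cyclohex-1-en-1-yl trifluoromethanesulfonate, via lithium enolate 21 (not isolated)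
Conditions: LiBH(s-Bu)3 (1.05 equiv), THF, −78 °C; then PhNTf2 (1.1 equiv), −78 °C to rt
Reagents that add atoms: N-phenylbis(trifluoromethanesulfonimide), O=S(=O)(N(c1ccccc1)S(=O)(=O)C(F)(F)F)C(F)(F)F
Why: Conjugate reduction by the bulky borohydride (the carbonyl is shielded by CMe2 and the α-methyl group) gives one regiodefined tetrasubstituted enolate, which is O-triflated (reductive enol triflation); the carbinol carbon is untouched and its descriptor changes only by priority.

**Step 11**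
Reactants: 22 (4S)-2,6,6-trimethyl-4-(triethylsilyloxy)cyclohex-1-en-1-yl trifluoromethanesulfonate; 4 (E)-3-methylpent-2-en-4-yn-1-ol
Product: 23 (E)-3-methyl-5-[(4S)-2,6,6-trimethyl-4-(triethylsilyloxy)cyclohex-1-en-1-yl]pent-2-en-4-yn-1-ol
Conditions: Pd(PPh3)4 (5 mol%), CuI (10 mol%), Et3N, DMF, rt to 45 °C
Reagents that add atoms: none
Why: Sonogashira coupling of the vinyl triflate with the terminal alkyne forms the C6–C7 bond with the 9E geometry of 4 retained.

**Step 12**
Reactants: 23 (E)-3-methyl-5-[(4S)-2,6,6-trimethyl-4-(triethylsilyloxy)cyclohex-1-en-1-yl]pent-2-en-4-yn-1-ol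
Product: 24 [(E)-5-[(4S)-4-hydroxy-2,6,6-trimethylcyclohex-1-en-1-yl]-3-methylpent-2-en-4-ynyl]triphenylphosphonium bromide
Conditions: PPh3·HBr (1.15 equiv), MeOH, rt
Reagents that add atoms: triphenylphosphine hydrobromide, [Br-].c1ccc(cc1)[PH+](c1ccccc1)c1ccccc1
Why: Standard carotenoid Wittig-salt formation: the protonated primary allylic alcohol is displaced by PPh3 at the unhindered terminus, and the acidic methanol cleaves the silyl ether at the same time; the secondary carbinol is not involved.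

**Step 13**
Reactants: 24 [(E)-5-[(4S)-4-hydroxy-2,6,6-trimethylcyclohex-1-en-1-yl]-3-methylpent-2-en-4-ynyl]triphenylphosphonium bromide; 25 (2E,4E,6E)-2,7-dimethylocta-2,4,6-trienedial
Product: 27 (2E,4E,6E,8E,10E)-13-[(4S)-4-hydroxy-2,6,6-trimethylcyclohex-1-en-1-yl]-2,7,11-trimethyltrideca-2,4,6,8,10-pentaen-12-ynal, via ring A ylide 26 (not isolated)
Conditions: 25 (3 equiv), NaOMe (1.1 equiv), MeOH/CH2Cl2, −10 °C to rt; crude warmed in EtOAc/heptane, 60 °C
Reagents that add atoms: none
Why: Wittig olefination on one end of the symmetric dialdehyde (used in excess so that only one aldehyde reacts) forms C11=C12, and the sterically hindered 11Z isomer isomerises to E on gentle warming.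

**Step 14**
Reactants: 27 (2E,4E,6E,8E,10E)-13-[(4S)-4-hydroxy-2,6,6-trimethylcyclohex-1-en-1-yl]-2,7,11-trimethyltrideca-2,4,6,8,10-pentaen-12-ynal; 17 [(E)-5-[(1R,6R)-1-hydroxy-2,2,6-trimethyl-4-oxocyclohexyl]-3-methyl-4-oxopent-2-enyl]triphenylphosphonium bromide
Product: 29 (3S,5'R,6'R)-3,6'-dihydroxy-7,8-didehydro-5',6',7',8'-tetrahydro-β,β-carotene-3',8'-dione (CNP0128854.2), via ring B ylide 28 (not isolated)
Conditions: 1,2-epoxybutane/EtOH (10:1), 65 °C, dark, Ar; all-E isomer crystallised after brief warming in EtOAc/heptane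
Reagents that add atoms: none
Why: Wittig olefination with a keto-stabilised vinylogous ylide, generated without added strong base (the epoxide scavenges HBr) so that the tertiary β-hydroxy ketone does not undergo retro-aldol cleavage, forms C11'=C12'; no stereocenter is touched and the hindered 11'Z isomer goes to E.

**Compound list**
1 | 2,6-dimethylphenol | Cc1cccc(C)c1O | starting material
2 | 4-methoxy-2,6-dimethylphenol | COc1cc(C)c(O)c(C)c1 | intermediate
3 | 4,4-dimethoxy-2,6-dimethylcyclohexa-2,5-dien-1-one | COC1(OC)C=C(C)C(=O)C(C)=C1 | intermediate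
4 | (E)-3-methylpent-2-en-4-yn-1-ol | C#C/C(C)=C/CO | starting material
5 | dilithio enynol: lithium (E)-5-lithio-3-methylpent-2-en-4-yn-1-olate | [Li]OC/C=C(C)/C#C[Li] | intermediate
6 | dilithium ketal adduct: dilithium dialkoxide of 1-[(E)-5-hydroxy-3-methylpent-3-en-1-ynyl]-4,4-dimethoxy-2,6-dimethylcyclohexa-2,5-dien-1-ol | [Li]OC/C=C(C)/C#CC1(O[Li])C(C)=CC(OC)(OC)C=C1C | intermediate
7 | bis-silyl ketal: bis(triethylsilyl) ether of 1-[(E)-5-hydroxy-3-methylpent-3-en-1-ynyl]-4,4-dimethoxy-2,6-dimethylcyclohexa-2,5-dien-1-ol | CC[Si](CC)(CC)OC/C=C(C)/C#CC1(O[Si](CC)(CC)CC)C(C)=CC(OC)(OC)C=C1C | intermediate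
8 | 3,5-dimethyl-4-[(E)-3-methyl-5-(triethylsilyloxy)pent-3-en-1-ynyl]-4-(triethylsilyloxy)cyclohexa-2,5-dien-1-one (achiral) | CC[Si](CC)(CC)OC/C=C(C)/C#CC1(O[Si](CC)(CC)CC)C(C)=CC(=O)C=C1C | intermediate
9 | silyl dienol ether: diethoxy(methyl)silyl dienol ether of 10 | CC[Si](CC)(CC)OC/C=C(C)/C#C[C@@]1(O[Si](CC)(CC)CC)[C@H](C)C=C(O[Si](C)(OCC)OCC)C=C1C | intermediate
10 | (4R,5R)-3,5-dimethyl-4-[(E)-3-methyl-5-(triethylsilyloxy)pent-3-en-1-ynyl]-4-(triethylsilyloxy)cyclohex-2-en-1-one (5-methyl cis to 4-O) | CC[Si](CC)(CC)OC/C=C(C)/C#C[C@@]1(O[Si](CC)(CC)CC)[C@H](C)CC(=O)C=C1C | intermediate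
11 | trimethylsilyl enol ether of 12 | CC[Si](CC)(CC)OC/C=C(C)/C#C[C@@]1(O[Si](CC)(CC)CC)[C@H](C)CC(O[Si](C)(C)C)=CC1(C)C | intermediate
12 | (4R,5R)-3,3,5-trimethyl-4-[(E)-3-methyl-5-(triethylsilyloxy)pent-3-en-1-ynyl]-4-(triethylsilyloxy)cyclohexan-1-one | CC[Si](CC)(CC)OC/C=C(C)/C#C[C@@]1(O[Si](CC)(CC)CC)[C@H](C)CC(=O)CC1(C)C | intermediate
13 | (4S,5R)-4-[(1Z,3E)-2-(benzyldimethylsilyl)-3-methyl-5-(triethylsilyloxy)penta-1,3-dienyl]-3,3,5-trimethyl-4-(triethylsilyloxy)cyclohexan-1-one | CC[Si](CC)(CC)OC/C=C(C)/C([Si](C)(C)Cc2ccccc2)=C/[C@@]1(O[Si](CC)(CC)CC)[C@H](C)CC(=O)CC1(C)C | intermediate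
14 | fluorosilane diol: (4S,5R)-4-[(1Z,3E)-2-(fluorodimethylsilyl)-5-hydroxy-3-methylpenta-1,3-dienyl]-4-hydroxy-3,3,5-trimethylcyclohexan-1-one | OC/C=C(C)/C([Si](C)(C)F)=C/[C@@]1(O)[C@H](C)CC(=O)CC1(C)C | intermediate
15 | (4R,5R)-4-hydroxy-4-[(E)-5-hydroxy-3-methyl-2-oxopent-3-enyl]-3,3,5-trimethylcyclohexan-1-one | OC/C=C(\C)C(=O)C[C@@]1(O)[C@H](C)CC(=O)CC1(C)C | intermediate
16 | allylic bromide: (4R,5R)-4-[(E)-5-bromo-3-methyl-2-oxopent-3-enyl]-4-hydroxy-3,3,5-trimethylcyclohexan-1-one | BrC/C=C(\C)C(=O)C[C@@]1(O)[C@H](C)CC(=O)CC1(C)C | intermediate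
17 | [(E)-5-[(1R,6R)-1-hydroxy-2,2,6-trimethyl-4-oxocyclohexyl]-3-methyl-4-oxopent-2-enyl]triphenylphosphonium bromide | [Br-].O=C(C[C@@]1(O)[C@H](C)CC(=O)CC1(C)C)/C(C)=C/C[P+](c2ccccc2)(c3ccccc3)c4ccccc4 | intermediate
18 | 2,6,6-trimethylcyclohex-2-ene-1,4-dione (ketoisophorone) | CC1=CC(=O)CC(C)(C)C1=O | starting material
19 | (4R)-4-hydroxy-2,6,6-trimethylcyclohex-2-en-1-one | CC1=C[C@H](O)CC(C)(C)C1=O | intermediate
20 | (4R)-2,6,6-trimethyl-4-(triethylsilyloxy)cyclohex-2-en-1-one | CC1=C[C@H](O[Si](CC)(CC)CC)CC(C)(C)C1=O | intermediate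
21 | lithium enolate: lithium (4S)-2,6,6-trimethyl-4-(triethylsilyloxy)cyclohex-1-en-1-olate | CC1=C(O[Li])C(C)(C)C[C@@H](O[Si](CC)(CC)CC)C1 | intermediate
22 | (4S)-2,6,6-trimethyl-4-(triethylsilyloxy)cyclohex-1-en-1-yl trifluoromethanesulfonate | CC1=C(OS(=O)(=O)C(F)(F)F)C(C)(C)C[C@@H](O[Si](CC)(CC)CC)C1 | intermediate
23 | (E)-3-methyl-5-[(4S)-2,6,6-trimethyl-4-(triethylsilyloxy)cyclohex-1-en-1-yl]pent-2-en-4-yn-1-ol | CC1=C(C#C/C(C)=C/CO)C(C)(C)C[C@@H](O[Si](CC)(CC)CC)C1 | intermediate
24 | [(E)-5-[(4S)-4-hydroxy-2,6,6-trimethylcyclohex-1-en-1-yl]-3-methylpent-2-en-4-ynyl]triphenylphosphonium bromide | [Br-].CC1=C(C#C/C(C)=C/C[P+](c2ccccc2)(c3ccccc3)c4ccccc4)C(C)(C)C[C@@H](O)C1 | intermediate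
25 | (2E,4E,6E)-2,7-dimethylocta-2,4,6-trienedial | O=C/C(C)=C/C=C/C=C(C)/C=O | starting material
26 | ring A ylide: triphenylphosphonium ylide of 24 | CC1=C(C#C/C(C)=C/C=P(c2ccccc2)(c3ccccc3)c4ccccc4)C(C)(C)C[C@@H](O)C1 | intermediate
27 | (2E,4E,6E,8E,10E)-13-[(4S)-4-hydroxy-2,6,6-trimethylcyclohex-1-en-1-yl]-2,7,11-trimethyltrideca-2,4,6,8,10-pentaen-12-ynal | CC1=C(C#C/C(C)=C/C=C/C(C)=C/C=C/C=C(C)/C=O)C(C)(C)C[C@@H](O)C1 | intermediate
28 | ring B ylide: triphenylphosphonium ylide of 17 | O=C(C[C@@]1(O)[C@H](C)CC(=O)CC1(C)C)/C(C)=C/C=P(c2ccccc2)(c3ccccc3)c4ccccc4 | intermediate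
29 | (3S,5'R,6'R)-3,6'-dihydroxy-7,8-didehydro-5',6',7',8'-tetrahydro-β,β-carotene-3',8'-dione, all-E (CNP0128854.2) | CC1=C(C#C/C(C)=C/C=C/C(C)=C/C=C/C=C(C)/C=C/C=C(\C)C(=O)C[C@@]2(O)[C@H](C)CC(=O)CC2(C)C)C(C)(C)C[C@@H](O)C1 | target

**Totals and risks**
Total step count: 14. Longest linear sequence: 8 (steps 1 to 7, then step 14).

Most likely to fail, first: step 3. The face selection (hydride anti to OSiEt3) and the selection between the two enone arms may be incomplete, or the catalyst may be too slow on this crowded β-carbon. The fallback sets out from 8 and reverses the order of the two conjugate additions. A copper-catalysed enantioselective conjugate methylation (Me3Al, copper thiophene-2-carboxylate, a BINOL-derived phosphoramidite, Et2O, −30 °C) desymmetrises 8 to the abscisic-acid-type enone (4S)-3,5,5-trimethyl-4-[(E)-3-methyl-5-(triethylsilyloxy)pent-3-en-1-ynyl]-4-(triethylsilyloxy)cyclohex-2-en-1-one F1. Its remaining ring alkene is then reduced under substrate control with [(Ph3P)CuH]6 in toluene (hydride anti to OSiEt3), and the route is rejoined at 12.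

Second: step 4. Methyl transfer to a β-carbon that is next to the fully substituted silyloxy carbon may stall. The fallback sets out from 10 and uses the free alcohol as a delivering group. Bu4NF buffered with AcOH (THF, 0 °C) gives (4R,5R)-4-hydroxy-4-[(E)-5-hydroxy-3-methylpent-3-en-1-ynyl]-3,5-dimethylcyclohex-2-en-1-one F2. MeMgBr (4 equiv) with catalytic CuI (THF, −20 °C) then adds methyl through the magnesium alkoxide to give (4R,5R)-4-hydroxy-4-[(E)-5-hydroxy-3-methylpent-3-en-1-ynyl]-3,3,5-trimethylcyclohexan-1-one F3. The free propargylic alcohol is hydrosilylated with BnMe2SiH and [Cp*Ru(MeCN)3]PF6 to (4S,5R)-4-[(1Z,3E)-2-(benzyldimethylsilyl)-5-hydroxy-3-methylpenta-1,3-dienyl]-4-hydroxy-3,3,5-trimethylcyclohexan-1-one F4. Debenzylation with Bu4NF brings it back to the route at 14, just before the peroxide oxidation.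

Third: step 5. The alkyne is buried between a quaternary carbon and a branched alkene and may resist the bulky ruthenium catalyst or give the wrong regioisomer. The fallback sets out from 12 and hydrates the alkyne directly with a π-acid: Ph3PAuNTf2 (2 mol%), H2O (5 equiv), 1,4-dioxane, rt. Water attacks the alkyne carbon that is remote from the electron-poor oxygenated carbon and next to the alkene, giving (4R,5R)-3,3,5-trimethyl-4-[(E)-3-methyl-2-oxo-5-(triethylsilyloxy)pent-3-enyl]-4-(triethylsilyloxy)cyclohexan-1-one F5. HF·pyridine in THF/pyridine removes both silyl groups and the route is rejoined at 15.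

**Further compounds**
F1 | step 3 | (4S)-3,5,5-trimethyl-4-[(E)-3-methyl-5-(triethylsilyloxy)pent-3-en-1-ynyl]-4-(triethylsilyloxy)cyclohex-2-en-1-one | CC[Si](CC)(CC)OC/C=C(C)/C#C[C@@]1(O[Si](CC)(CC)CC)C(C)=CC(=O)CC1(C)C
F2 | step 4 | (4R,5R)-4-hydroxy-4-[(E)-5-hydroxy-3-methylpent-3-en-1-ynyl]-3,5-dimethylcyclohex-2-en-1-one | OC/C=C(C)/C#C[C@@]1(O)[C@H](C)CC(=O)C=C1C
F3 | step 4 | (4R,5R)-4-hydroxy-4-[(E)-5-hydroxy-3-methylpent-3-en-1-ynyl]-3,3,5-trimethylcyclohexan-1-one | OC/C=C(C)/C#C[C@@]1(O)[C@H](C)CC(=O)CC1(C)C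
F4 | step 4 | (4S,5R)-4-[(1Z,3E)-2-(benzyldimethylsilyl)-5-hydroxy-3-methylpenta-1,3-dienyl]-4-hydroxy-3,3,5-trimethylcyclohexan-1-one | OC/C=C(C)/C([Si](C)(C)Cc2ccccc2)=C/[C@@]1(O)[C@H](C)CC(=O)CC1(C)C
F5 | step 5 | (4R,5R)-3,3,5-trimethyl-4-[(E)-3-methyl-2-oxo-5-(triethylsilyloxy)pent-3-enyl]-4-(triethylsilyloxy)cyclohexan-1-one | CC[Si](CC)(CC)OC/C=C(\C)C(=O)C[C@@]1(O[Si](CC)(CC)CC)[C@H](C)CC(=O)CC1(C)C
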